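**Retrosynthetic overview**

1. The C40 polyene is cut at C11=C12 and C11'=C12' (two successive Wittig reactions) into a C15 phosphonium salt carrying the 4-silyloxy ring, the C10 dialdehyde, and a C15 phosphonium salt carrying the 4-oxo ring.
2. Each C15 salt comes from a ring aldehyde (CHO on C6) and a C5 phosphonate (Horner–Wadsworth–Emmons, ester reduction, PPh3·HBr).
3. Both ring aldehydes come from one (2S,3S) nitromethyl ketone by a Nef reaction, the ketone being either reduced and silylated or ketalised.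
4. The nitromethyl ketone comes from an acyclic keto nitroalkene by an asymmetric intramolecular Michael addition (C5–C6 bond). This is the only ring-forming reaction: both six-membered rings come from this one closure, made before any chain building.
5. The keto nitroalkene comes from isobutyraldehyde, ethyl vinyl ketone and nitromethane.

Target: all-E (4S,5S,6S,5'S,6'S)-4-hydroxy-5,6,5',6'-tetrahydro-β,β-caroten-4'-one, C40H58O2. In both rings the C5 methyl is trans to the polyene at C6; the hydroxyl is equatorial, trans to the C5 methyl. Carotenoid numbering is used for positions; primed numbers belong to the keto half.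

Assumption: the (1R,2R) antipode of the amine–thiourea catalyst is taken to give the (2S,3S) ring; if the sense is the reverse, the equally available (1S,2S) antipode is used.

**Route**

Step 1
Reactants: 1 isobutyraldehyde (2-methylpropanal); 2 ethyl vinyl ketone (pent-1-en-3-one)
Product: 5 2,2-dimethyl-5-oxoheptanal, via enamine 3 (not isolated), via aminodihydropyran 4 (not isolated)
Conditions: pyrrolidine (1.05 equiv), K2CO3, 0 °C→rt; then 2, MeCN, rt; then AcOH/NaOAc/H2O, rt
Reagents that add atoms: pyrrolidine, C1CCNC1 (atoms kept only in 3 and 4); water, O (aldehyde oxygen of 5)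
Why: Stork enamine Michael addition: the enamine of isobutyraldehyde adds to the enone (as the aminodihydropyran) to build the quaternary carbon, and buffered hydrolysis releases the 1,5-keto aldehyde before it can undergo aldol cyclisation.

Step 2
Reactants: 5 2,2-dimethyl-5-oxoheptanal; 6 nitromethane
Product: 9 (E)-6,6-dimethyl-8-nitrooct-7-en-3-one, via nitro alcohol 7 (not isolated), via mesylate 8 (not isolated)
Conditions: 6 (5 equiv), KOt-Bu (5 mol %), THF/t-BuOH, 0 °C; evaporate; then MsCl, Et3N, CH2Cl2, 0 °C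
Reagents that add atoms: methanesulfonyl chloride, CS(=O)(=O)Cl (atoms kept only in 8)
Why: Henry (nitroaldol) addition to the non-enolisable aldehyde (nitromethane is far more acidic than the ketone, so no aldol closure competes) followed by E1cB loss of the mesylate gives the conjugated E nitroalkene, which has no γ-hydrogen and cannot deconjugate.

Step 3
Reactants: 9 (E)-6,6-dimethyl-8-nitrooct-7-en-3-one
Product: 10 (2S,3S)-2,4,4-trimethyl-3-(nitromethyl)cyclohexan-1-one
Conditions: 1-[(1R,2R)-2-aminocyclohexyl]-3-[3,5-bis(trifluoromethyl)phenyl]thiourea (15 mol %), PhCO2H (15 mol %), toluene (0.05 M), rt, 48 h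
Reagents that add atoms: none
Why: Key ring closure by an enamine-mediated intramolecular Michael addition (6-exo-trig): the Z-enamine of the ethyl ketone adds to the thiourea-bound nitroalkene through a chair with the methyl and nitrovinyl groups pseudo-equatorial, which gives the 2,3-trans ring, and the chiral catalyst directs attack to the Si face of the nitroalkene β-carbon, which sets 3S and with it 2S.

Step 4
Reactants: 10 (2S,3S)-2,4,4-trimethyl-3-(nitromethyl)cyclohexan-1-one
Product: 11 (1S,2S,3S)-2,4,4-trimethyl-3-(nitromethyl)cyclohexan-1-ol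
Conditions: NaBH4, CeCl3·7H2O, MeOH, −78 °C
Reagents that add atoms: none
Why: Luche reduction: axial hydride attack on the chair ketone (all three ring substituents equatorial) gives the equatorial 1S alcohol trans to the C2 methyl group, and minor epimers are removed by chromatography.

Step 5
Reactants: 11 (1S,2S,3S)-2,4,4-trimethyl-3-(nitromethyl)cyclohexan-1-ol
Product: 12 tert-butyldimethyl{[(1S,2S,3S)-2,4,4-trimethyl-3-(nitromethyl)cyclohexyl]oxy}silane
Conditions: t-BuMe2SiCl, imidazole, DMF, rt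
Reagents that add atoms: tert-butyldimethylsilyl chloride, CC(C)(C)[Si](C)(C)Cl
Why: Imidazole-mediated silylation of the secondary alcohol; the nitro group does not react and no stereocentre is touched.

Step 6
Reactants: 12 tert-butyldimethyl{[(1S,2S,3S)-2,4,4-trimethyl-3-(nitromethyl)cyclohexyl]oxy}silane
Product: 14 (1S,5S,6S)-5-[(tert-butyldimethylsilyl)oxy]-2,2,6-trimethylcyclohexane-1-carbaldehyde, via potassium nitronate 13 (not isolated)
Conditions: KOH (1.05 equiv), MeOH, 0 °C; then KMnO4 (0.7 equiv), MgSO4, H2O/CH2Cl2, 0 °C, 15 min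
Reagents that add atoms: potassium hydroxide, [K+].[OH-] (potassium kept only in 13); potassium permanganate, [K+].[O-][Mn](=O)(=O)=O (aldehyde oxygen of 14)
Why: Oxidative Nef reaction: permanganate cleaves the C=N bond of the nitronate to the aldehyde within minutes at 0 °C, and the formyl group stays equatorial (trans to the neighbouring methyl) because that is the favoured epimer.

Step 7
Reactants: 14 (1S,5S,6S)-5-[(tert-butyldimethylsilyl)oxy]-2,2,6-trimethylcyclohexane-1-carbaldehyde; 15 ethyl (2E)-4-(diethoxyphosphoryl)-3-methylbut-2-enoate (triethyl 3-methyl-4-phosphonocrotonate)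
Product: 17 ethyl (2E,4E)-5-[(1S,5S,6S)-5-[(tert-butyldimethylsilyl)oxy]-2,2,6-trimethylcyclohexyl]-3-methylpenta-2,4-dienoate, via lithiated phosphonate 16 (not isolated)
Conditions: 15, LiN(SiMe3)2, THF, −78 °C; then 14, DMPU, −78 °C→rt
Reagents that add atoms: lithium bis(trimethylsilyl)amide, [Li+].C[Si](C)(C)[N-][Si](C)(C)C (lithium kept only in 16)
Why: Vinylogous Horner–Wadsworth–Emmons olefination: the stabilised phosphonate anion gives the new disubstituted alkene E and mainly the 2E trisubstituted alkene (the minor 2Z isomer is removed by chromatography), and the ring stereocentres are untouched.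

Step 8
Reactants: 17 ethyl (2E,4E)-5-[(1S,5S,6S)-5-[(tert-butyldimethylsilyl)oxy]-2,2,6-trimethylcyclohexyl]-3-methylpenta-2,4-dienoate
Product: 18 (2E,4E)-5-[(1S,5S,6S)-5-[(tert-butyldimethylsilyl)oxy]-2,2,6-trimethylcyclohexyl]-3-methylpenta-2,4-dien-1-ol
Conditions: i-Bu2AlH (2.5 equiv), CH2Cl2, −78 °C; aq. KNaC4H4O6 (potassium sodium tartrate)
Reagents that add atoms: none
Why: 1,2-Reduction of the conjugated ester by the aluminium hydride gives the dienyl alcohol without touching the diene or the silyl ether.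

Step 9
Reactants: 18 (2E,4E)-5-[(1S,5S,6S)-5-[(tert-butyldimethylsilyl)oxy]-2,2,6-trimethylcyclohexyl]-3-methylpenta-2,4-dien-1-ol
Product: 19 {(2E,4E)-5-[(1S,5S,6S)-5-[(tert-butyldimethylsilyl)oxy]-2,2,6-trimethylcyclohexyl]-3-methylpenta-2,4-dien-1-yl}triphenylphosphonium bromide
Conditions: PPh3·HBr (1.1 equiv), CH2Cl2, 0 °C→rt
Reagents that add atoms: triphenylphosphine hydrobromide, [Br-].c1ccc(cc1)[PH+](c1ccccc1)c1ccccc1
Why: SN1-type phosphonium salt formation: the acid ionises the allylic alcohol to a pentadienyl cation that PPh3 traps at the unhindered primary terminus to give the E,E salt, and the aprotic medium keeps the silyl ether.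

Step 10
Reactants: 10 (2S,3S)-2,4,4-trimethyl-3-(nitromethyl)cyclohexan-1-one
Product: 20 (6S,7S)-6,8,8-trimethyl-7-(nitromethyl)-1,4-dioxaspiro[4.5]decane
Conditions: Me3SiOCH2CH2OSiMe3, Me3SiOTf (5 mol %), CH2Cl2, −78→−20 °C
Reagents that add atoms: 1,2-bis(trimethylsilyloxy)ethane, C[Si](C)(C)OCCO[Si](C)(C)C
Why: Noyori ketalisation: silyl triflate catalysis at low temperature masks the ketone without enolising it, so the methyl-bearing α-stereocentre is kept.

Step 11
Reactants: 20 (6S,7S)-6,8,8-trimethyl-7-(nitromethyl)-1,4-dioxaspiro[4.5]decane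
Product: 22 (6S,7S)-6,8,8-trimethyl-1,4-dioxaspiro[4.5]decane-7-carbaldehyde, via potassium nitronate 21 (not isolated)
Conditions: KOH (1.05 equiv), MeOH, 0 °C; then KMnO4 (0.7 equiv), MgSO4, H2O/CH2Cl2, 0 °C, 15 min
Reagents that add atoms: potassium hydroxide, [K+].[OH-] (potassium kept only in 21); potassium permanganate, [K+].[O-][Mn](=O)(=O)=O (aldehyde oxygen of 22)
Why: Oxidative Nef reaction as in step 6; with the ketone masked only the formyl-bearing centre can epimerise, and it stays trans (equatorial).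

Step 12
Reactants: 22 (6S,7S)-6,8,8-trimethyl-1,4-dioxaspiro[4.5]decane-7-carbaldehyde; 15 ethyl (2E)-4-(diethoxyphosphoryl)-3-methylbut-2-enoate
Product: 24 ethyl (2E,4E)-3-methyl-5-[(6S,7S)-6,8,8-trimethyl-1,4-dioxaspiro[4.5]decan-7-yl]penta-2,4-dienoate, via sodiated phosphonate 23 (not isolated)
Conditions: 15, NaN(SiMe3)2, THF, −78 °C; then 22, −78 °C→rt
Reagents that add atoms: sodium bis(trimethylsilyl)amide, [Na+].C[Si](C)(C)[N-][Si](C)(C)C (sodium kept only in 23)
Why: Vinylogous Horner–Wadsworth–Emmons olefination: the sodium salt of the stabilised phosphonate, made with a non-nucleophilic amide base, adds to the aldehyde at low temperature and gives the E,E dienoate (the minor 2Z isomer is removed by chromatography) with the ketal and both stereocentres intact.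

Step 13
Reactants: 24 ethyl (2E,4E)-3-methyl-5-[(6S,7S)-6,8,8-trimethyl-1,4-dioxaspiro[4.5]decan-7-yl]penta-2,4-dienoate
Product: 25 (2E,4E)-3-methyl-5-[(6S,7S)-6,8,8-trimethyl-1,4-dioxaspiro[4.5]decan-7-yl]penta-2,4-dien-1-ol
Conditions: i-Bu2AlH (2.5 equiv), CH2Cl2, −78 °C; aq. KNaC4H4O6 (potassium sodium tartrate)
Reagents that add atoms: none
Why: 1,2-Reduction of the conjugated ester to the dienyl alcohol; the ketal is inert to the hydride.

Step 14
Reactants: 25 (2E,4E)-3-methyl-5-[(6S,7S)-6,8,8-trimethyl-1,4-dioxaspiro[4.5]decan-7-yl]penta-2,4-dien-1-ol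
Product: 27 {(2E,4E)-3-methyl-5-[(1S,6S)-2,2,6-trimethyl-5-oxocyclohexyl]penta-2,4-dien-1-yl}triphenylphosphonium bromide, via ketal phosphonium bromide 26 (not isolated)
Conditions: PPh3·HBr (1.1 equiv), MeOH, rt; then 1 M aq. HBr (cat.), acetone, rt
Reagents that add atoms: triphenylphosphine hydrobromide, [Br-].c1ccc(cc1)[PH+](c1ccccc1)c1ccccc1; water, O (ketone oxygen of 27)
Why: Phosphonium salt formation as in step 9 followed by mild acid hydrolysis of the dioxolane, which is faster than acid enolisation, so the α-methyl centre of the ketone is kept.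

Step 15
Reactants: 27 {(2E,4E)-3-methyl-5-[(1S,6S)-2,2,6-trimethyl-5-oxocyclohexyl]penta-2,4-dien-1-yl}triphenylphosphonium bromide; 28 (2E,4E,6E)-2,7-dimethylocta-2,4,6-trienedial (C10 dialdehyde)
Product: 30 (2E,4E,6E,8E,10E,12E)-2,7,11-trimethyl-13-[(1S,6S)-2,2,6-trimethyl-5-oxocyclohexyl]trideca-2,4,6,8,10,12-hexaenal, via phosphonium ylide 29 (not isolated)
Conditions: 28 (3 equiv), 1,2-epoxybutane, EtOH, 65 °C, 18 h, dark, argon; then heptane, reflux
Reagents that add atoms: none
Why: Wittig olefination under base-free conditions (bromide opens the epoxide and the alkoxide formed generates the ylide): the excess dialdehyde favours mono-olefination, the semi-stabilised ylide leaves the hindered ketone alone, and heating converts the Z isomer of the new alkene into the all-E polyene.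

Step 16
Reactants: 30 (2E,4E,6E,8E,10E,12E)-2,7,11-trimethyl-13-[(1S,6S)-2,2,6-trimethyl-5-oxocyclohexyl]trideca-2,4,6,8,10,12-hexaenal; 19 {(2E,4E)-5-[(1S,5S,6S)-5-[(tert-butyldimethylsilyl)oxy]-2,2,6-trimethylcyclohexyl]-3-methylpenta-2,4-dien-1-yl}triphenylphosphonium bromide
Product: 32 all-E (4S,5S,6S,5'S,6'S)-4-[(tert-butyldimethylsilyl)oxy]-5,6,5',6'-tetrahydro-β,β-caroten-4'-one, via phosphonium ylide 31 (not isolated)
Conditions: 1,2-epoxybutane, EtOH, 65 °C, dark, argon; then heptane, reflux; crystallise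
Reagents that add atoms: none
Why: The second Wittig olefination joins the two halves at C11=C12, and thermal isomerisation with crystallisation gives the all-E C40 polyene; no stereocentre is formed or touched.

Step 17
Reactants: 32 all-E (4S,5S,6S,5'S,6'S)-4-[(tert-butyldimethylsilyl)oxy]-5,6,5',6'-tetrahydro-β,β-caroten-4'-one
Product: 33 all-E (4S,5S,6S,5'S,6'S)-4-hydroxy-5,6,5',6'-tetrahydro-β,β-caroten-4'-one (CNP0107241.1)
Conditions: Bu4NF, AcOH (1:1), THF, rt, dark, argon
Reagents that add atoms: none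
Why: Fluoride-mediated desilylation buffered with acetic acid frees the 4-hydroxyl without epimerising the ketone α-centre or harming the polyene.

**Compound list**

1 | isobutyraldehyde (2-methylpropanal) | CC(C)C=O | starting material
2 | ethyl vinyl ketone (pent-1-en-3-one) | CCC(=O)C=C | starting material
3 | 1-(2-methylprop-1-en-1-yl)pyrrolidine | CC(C)=CN1CCCC1 | intermediate
4 | 6-ethyl-3,3-dimethyl-2-(pyrrolidin-1-yl)-3,4-dihydro-2H-pyran (racemic) | CCC1=CCC(C)(C)C(N2CCCC2)O1 | intermediate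
5 | 2,2-dimethyl-5-oxoheptanal | CCC(=O)CCC(C)(C)C=O | intermediate
6 | nitromethane | C[N+](=O)[O-] | starting material
7 | 7-hydroxy-6,6-dimethyl-8-nitrooctan-3-one (racemic) | CCC(=O)CCC(C)(C)C(O)C[N+](=O)[O-] | intermediate
8 | 3,3-dimethyl-1-nitro-6-oxooctan-2-yl methanesulfonate (racemic) | CCC(=O)CCC(C)(C)C(OS(C)(=O)=O)C[N+](=O)[O-] | intermediate
9 | (E)-6,6-dimethyl-8-nitrooct-7-en-3-one | CCC(=O)CCC(C)(C)/C=C/[N+](=O)[O-] | intermediate
10 | (2S,3S)-2,4,4-trimethyl-3-(nitromethyl)cyclohexan-1-one | [O-][N+](=O)C[C@H]1[C@H](C)C(=O)CCC1(C)C | intermediate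
11 | (1S,2S,3S)-2,4,4-trimethyl-3-(nitromethyl)cyclohexan-1-ol | [O-][N+](=O)C[C@H]1[C@H](C)[C@@H](O)CCC1(C)C | intermediate
12 | tert-butyldimethyl{[(1S,2S,3S)-2,4,4-trimethyl-3-(nitromethyl)cyclohexyl]oxy}silane | [O-][N+](=O)C[C@H]1[C@H](C)[C@@H](O[Si](C)(C)C(C)(C)C)CCC1(C)C | intermediate
13 | potassium nitronate of 12 | [K+].[O-][N+]([O-])=C[C@H]1[C@H](C)[C@@H](O[Si](C)(C)C(C)(C)C)CCC1(C)C | intermediate
14 | (1S,5S,6S)-5-[(tert-butyldimethylsilyl)oxy]-2,2,6-trimethylcyclohexane-1-carbaldehyde | O=C[C@H]1[C@H](C)[C@@H](O[Si](C)(C)C(C)(C)C)CCC1(C)C | intermediate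
15 | ethyl (2E)-4-(diethoxyphosphoryl)-3-methylbut-2-enoate | CCOC(=O)/C=C(C)/CP(=O)(OCC)OCC | starting material
16 | lithium salt of 15 (carbanion at C4) | [Li+].CCOC(=O)/C=C(C)/[CH-]P(=O)(OCC)OCC | intermediate
17 | ethyl (2E,4E)-5-[(1S,5S,6S)-5-[(tert-butyldimethylsilyl)oxy]-2,2,6-trimethylcyclohexyl]-3-methylpenta-2,4-dienoate | CCOC(=O)/C=C(C)/C=C/[C@H]1[C@H](C)[C@@H](O[Si](C)(C)C(C)(C)C)CCC1(C)C | intermediate
18 | (2E,4E)-5-[(1S,5S,6S)-5-[(tert-butyldimethylsilyl)oxy]-2,2,6-trimethylcyclohexyl]-3-methylpenta-2,4-dien-1-ol | OC/C=C(C)/C=C/[C@H]1[C@H](C)[C@@H](O[Si](C)(C)C(C)(C)C)CCC1(C)C | intermediate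
19 | {(2E,4E)-5-[(1S,5S,6S)-5-[(tert-butyldimethylsilyl)oxy]-2,2,6-trimethylcyclohexyl]-3-methylpenta-2,4-dien-1-yl}triphenylphosphonium bromide | [Br-].c1ccccc1[P+](c1ccccc1)(c1ccccc1)C/C=C(C)/C=C/[C@H]1[C@H](C)[C@@H](O[Si](C)(C)C(C)(C)C)CCC1(C)C | intermediate
20 | (6S,7S)-6,8,8-trimethyl-7-(nitromethyl)-1,4-dioxaspiro[4.5]decane | [O-][N+](=O)C[C@H]1[C@H](C)C2(OCCO2)CCC1(C)C | intermediate
21 | potassium nitronate of 20 | [K+].[O-][N+]([O-])=C[C@H]1[C@H](C)C2(OCCO2)CCC1(C)C | intermediate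
22 | (6S,7S)-6,8,8-trimethyl-1,4-dioxaspiro[4.5]decane-7-carbaldehyde | O=C[C@H]1[C@H](C)C2(OCCO2)CCC1(C)C | intermediate
23 | sodium salt of 15 (carbanion at C4) | [Na+].CCOC(=O)/C=C(C)/[CH-]P(=O)(OCC)OCC | intermediate
24 | ethyl (2E,4E)-3-methyl-5-[(6S,7S)-6,8,8-trimethyl-1,4-dioxaspiro[4.5]decan-7-yl]penta-2,4-dienoate | CCOC(=O)/C=C(C)/C=C/[C@H]1[C@H](C)C2(OCCO2)CCC1(C)C | intermediate
25 | (2E,4E)-3-methyl-5-[(6S,7S)-6,8,8-trimethyl-1,4-dioxaspiro[4.5]decan-7-yl]penta-2,4-dien-1-ol | OC/C=C(C)/C=C/[C@H]1[C@H](C)C2(OCCO2)CCC1(C)C | intermediate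
26 | {(2E,4E)-3-methyl-5-[(6S,7S)-6,8,8-trimethyl-1,4-dioxaspiro[4.5]decan-7-yl]penta-2,4-dien-1-yl}triphenylphosphonium bromide | [Br-].c1ccccc1[P+](c1ccccc1)(c1ccccc1)C/C=C(C)/C=C/[C@H]1[C@H](C)C2(OCCO2)CCC1(C)C | intermediate
27 | {(2E,4E)-3-methyl-5-[(1S,6S)-2,2,6-trimethyl-5-oxocyclohexyl]penta-2,4-dien-1-yl}triphenylphosphonium bromide | [Br-].c1ccccc1[P+](c1ccccc1)(c1ccccc1)C/C=C(C)/C=C/[C@H]1[C@H](C)C(=O)CCC1(C)C | intermediate
28 | (2E,4E,6E)-2,7-dimethylocta-2,4,6-trienedial | O=C/C(C)=C/C=C/C=C(C)/C=O | starting material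
29 | ylide of 27 | c1ccccc1[P+](c1ccccc1)(c1ccccc1)[CH-]/C=C(C)/C=C/[C@H]1[C@H](C)C(=O)CCC1(C)C | intermediate
30 | (2E,4E,6E,8E,10E,12E)-2,7,11-trimethyl-13-[(1S,6S)-2,2,6-trimethyl-5-oxocyclohexyl]trideca-2,4,6,8,10,12-hexaenal | O=C/C(C)=C/C=C/C=C(C)/C=C/C=C(C)/C=C/[C@H]1[C@H](C)C(=O)CCC1(C)C | intermediate
31 | ylide of 19 | c1ccccc1[P+](c1ccccc1)(c1ccccc1)[CH-]/C=C(C)/C=C/[C@H]1[C@H](C)[C@@H](O[Si](C)(C)C(C)(C)C)CCC1(C)C | intermediate
32 | all-E (4S,5S,6S,5'S,6'S)-4-[(tert-butyldimethylsilyl)oxy]-5,6,5',6'-tetrahydro-β,β-caroten-4'-one | CC(/C=C/C=C(C)/C=C/[C@H]1[C@H](C)[C@@H](O[Si](C)(C)C(C)(C)C)CCC1(C)C)=C\C=C\C=C(C)\C=C\C=C(C)\C=C\[C@H]1[C@H](C)C(=O)CCC1(C)C | intermediate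
33 | all-E (4S,5S,6S,5'S,6'S)-4-hydroxy-5,6,5',6'-tetrahydro-β,β-caroten-4'-one | CC(/C=C/C=C(C)/C=C/[C@H]1[C@H](C)[C@@H](O)CCC1(C)C)=C\C=C\C=C(C)\C=C\C=C(C)\C=C\[C@H]1[C@H](C)C(=O)CCC1(C)C | target

**Step count**

Total step count: 17.
Longest linear sequence: 11 steps (steps 1–9, 16, 17; equally steps 1–3, 10–17).

**Steps most likely to fail**

Step 3 (enantio- and diastereocontrol of the enamine Michael closure; the acceptor carbon is neopentylic and the 2,3-cis epimer may accompany the product). Fallback: set out from 9 and close the ring without asymmetric induction, using n-butylamine and benzoic acid in toluene, to obtain racemic trans-2,4,4-trimethyl-3-(nitromethyl)cyclohexan-1-one F1. Reduce it with NaBH4 and CeCl3·7H2O to racemic all-equatorial 2,4,4-trimethyl-3-(nitromethyl)cyclohexan-1-ol F2. Resolve F2 by acylation with vinyl acetate and Burkholderia cepacia lipase (Amano PS) in t-BuOMe, which converts the 1R enantiomer into (1R,2R,3R)-2,4,4-trimethyl-3-(nitromethyl)cyclohexyl acetate F3 and leaves the (1S,2S,3S) alcohol. That alcohol is compound 11, where the route is rejoined; the portion needed for the keto half is oxidised with Dess–Martin periodinane back to 10.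

Step 6 (oxidative Nef reaction on a hindered nitromethyl group, with over-oxidation to the acid or incomplete conversion; the same reaction recurs in step 11). Fallback: set out from 12 and reduce the nitro group with SnCl2·2H2O, PhSH and Et3N in MeCN to (1S,5S,6S)-5-[(tert-butyldimethylsilyl)oxy]-2,2,6-trimethylcyclohexane-1-carbaldehyde oxime F4. Cleave the oxime with aqueous TiCl3 buffered with NH4OAc, which comes back to the route at 14. In the ketal series the same two operations lead from 20 through (6S,7S)-6,8,8-trimethyl-1,4-dioxaspiro[4.5]decane-7-carbaldehyde oxime F5 back to the route at 22.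

Step 15 (mono-olefination of a symmetrical dialdehyde; bis-olefination and loss of the advanced salt). Fallback: set out from 28 and treat it with HC(OMe)3 (0.5 equiv) and a trace of p-toluenesulfonic acid in MeOH, recycling dialdehyde and bis-acetal, to obtain (2E,4E,6E)-8,8-dimethoxy-2,7-dimethylocta-2,4,6-trienal F6. Run the Wittig reaction of 27 (1,2-epoxybutane, EtOH, 65 °C) on this mono-protected dialdehyde to obtain (2S,3S)-3-[(1E,3E,5E,7E,9E,11E)-13,13-dimethoxy-3,7,12-trimethyltrideca-1,3,5,7,9,11-hexaen-1-yl]-2,4,4-trimethylcyclohexan-1-one F7. Hydrolyse the acetal with dilute aqueous citric acid in acetone, which comes back to the route at 30.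

**Further compounds**

F1 | step 3 | racemic (2S,3S)/(2R,3R)-2,4,4-trimethyl-3-(nitromethyl)cyclohexan-1-one | [O-][N+](=O)C[C@H]1[C@H](C)C(=O)CCC1(C)C.[O-][N+](=O)C[C@@H]1[C@@H](C)C(=O)CCC1(C)C
F2 | step 3 | racemic (1S,2S,3S)/(1R,2R,3R)-2,4,4-trimethyl-3-(nitromethyl)cyclohexan-1-ol | [O-][N+](=O)C[C@H]1[C@H](C)[C@@H](O)CCC1(C)C.[O-][N+](=O)C[C@@H]1[C@@H](C)[C@H](O)CCC1(C)C
F3 | step 3 | (1R,2R,3R)-2,4,4-trimethyl-3-(nitromethyl)cyclohexyl acetate | [O-][N+](=O)C[C@@H]1[C@@H](C)[C@H](OC(C)=O)CCC1(C)C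
F4 | step 6 | (1S,5S,6S)-5-[(tert-butyldimethylsilyl)oxy]-2,2,6-trimethylcyclohexane-1-carbaldehyde oxime (E/Z mixture) | ON=C[C@H]1[C@H](C)[C@@H](O[Si](C)(C)C(C)(C)C)CCC1(C)C
F5 | step 6 | (6S,7S)-6,8,8-trimethyl-1,4-dioxaspiro[4.5]decane-7-carbaldehyde oxime (E/Z mixture) | ON=C[C@H]1[C@H](C)C2(OCCO2)CCC1(C)C
F6 | step 15 | (2E,4E,6E)-8,8-dimethoxy-2,7-dimethylocta-2,4,6-trienal | COC(OC)/C(C)=C/C=C/C=C(C)/C=O
F7 | step 15 | (2S,3S)-3-[(1E,3E,5E,7E,9E,11E)-13,13-dimethoxy-3,7,12-trimethyltrideca-1,3,5,7,9,11-hexaen-1-yl]-2,4,4-trimethylcyclohexan-1-one | COC(OC)/C(C)=C/C=C/C=C(C)/C=C/C=C(C)/C=C/[C@H]1[C@H](C)C(=O)CCC1(C)C
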